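**Plan**

Atom numbers used throughout: ring A = C1, C2, C3 (C=O), C4 (CH3 and the C19 oxymethylene), C5, C10; ring B = C5, C6 (OH), C7, C8 (CH3), C9 (CH3 and the C11–C12 chain), C10; butenolide = C13–C16.
Retrosynthetic cuts, in order: the C19–O aryl-propanoate ester; the butenolide at C13=C14 and C13–C16; C4–C19; C4–C5 (ring A); C10–C1; C9–C11; last, C8–C9 and C5–C6 (ring B).
Forward: ring B is made first from allyl 2-methylacetoacetate and crotonaldehyde; the ester is then exchanged for the C9 allyl group (C11–C13), the C1–C4 chain is added at C10, oxygen is moved to C6, ring A is closed at C4–C5, C19 and the aryl ester are attached, and the butenolide ring is built last.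
Enabling feature: ring B holds the C5–C10(O)–C9(CH3) unit of a 2-methyl beta-ketoester next to the C8(CH3)–C7–C6(O) unit of crotonaldehyde, so one Michael bond (C8–C9) and one aldol bond (C5–C6) give the ring; the ester only activates C9.
Stereochemistry: C8 from the diarylprolinol catalyst; C9 from allylation anti to the C8 methyl; C6 from oxazaborolidine-controlled reduction; C4 from aldol attack anti to the C6 silyloxy group.

Key step: step 2

Remark: the ester carbon of the ketoester is treated as a traceless activating group. The C9 configuration formed in the Michael step is not relied on, because C9 passes through an enolate and is fixed when CO2 is expelled in step 3.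

**Step 1**
Reactants: 1 allyl 3-oxobutanoate; 2 iodomethane
Product: 3 allyl 2-methyl-3-oxobutanoate
Conditions: K2CO3, acetone, 50 °C
Reagents that add atoms: none
Why: SN2 C-alkylation of the doubly stabilised acetoacetate enolate with one equivalent of iodomethane under carbonate conditions should give the monomethyl ketoester, whose stereocentre is freely epimerisable and of no consequence.

**Step 2**
Reactants: 3 allyl 2-methyl-3-oxobutanoate; 4 (E)-but-2-enal
Product: 6 allyl (6S)-1,6-dimethyl-2-oxocyclohex-3-ene-1-carboxylate, via keto aldehyde 5 (not isolated)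
Conditions: (R)-2-[diphenyl(trimethylsilyloxy)methyl]pyrrolidine (10 mol %), PhCO2H (10 mol %), toluene, 0 °C → rt; then p-toluenesulfonic acid monohydrate (20 mol %), toluene, 60 °C
Reagents that add atoms: none
Why: The secondary amine condenses with 4 to an (E)-iminium ion whose diphenyl(silyloxy)methyl group blocks one face, so the enol of 3 adds through C9 to the Si face of C8 (iminium-catalysed Michael addition) and hydrolysis releases keto aldehyde 5 and the catalyst. Acid then enolises the methyl ketone toward C5, the only position left once C9 is quaternary, and C5 adds to the aldehyde carbon C6 in a 6-(enolendo)-exo-trig aldol closure of ring B, followed by dehydration to the conjugated enone. The closest known reaction type is the secondary-amine-catalysed Michael addition of beta-ketoesters to enals followed by intramolecular aldol condensation to cyclohexenones. C8 (S) is set by the catalyst, whereas C9 forms without useful control, which is tolerated because both C9 epimers converge in step 3. The step therefore needs only enantiofacial attack at C8 and C- rather than O-alkylation, secured by the s-trans (E)-iminium geometry and the soft hydrogen-bonded ketoester enol; the aldehyde alpha-carbon C7 cannot compete in the closure because it could only form a four-membered ring.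

**Step 3**
Reactants: 6 allyl (6S)-1,6-dimethyl-2-oxocyclohex-3-ene-1-carboxylate
Product: 7 (5S,6R)-6-allyl-5,6-dimethylcyclohex-2-en-1-one
Conditions: Pd(PPh3)4 (5 mol %), THF, 25 °C
Reagents that add atoms: none
Why: Zerovalent palladium ionises the allyl ester, CO2 is lost and the cross-conjugated enolate recombines with the pi-allyl cation at C9 (Tsuji decarboxylative allylation) anti to the C8 methyl, which allylic strain holds pseudoaxial, so both epimers of 6 should converge on the cis-dimethyl ketone with C9 (R).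

**Step 4**
Reactants: 7 (5S,6R)-6-allyl-5,6-dimethylcyclohex-2-en-1-one
Product: 8 (5S,6R)-6-allyl-2-iodo-5,6-dimethylcyclohex-2-en-1-one
Conditions: I2, pyridine/CH2Cl2, 0 °C → rt
Reagents that add atoms: iodine, II
Why: Pyridine adds reversibly to C6, the resulting enolate is iodinated at C5 and pyridine is expelled (Baylis–Hillman-type alpha-iodination of an enone), a sequence that is fast for an enone with an unsubstituted beta-carbon and leaves the terminal alkene alone.

**Step 5**
Reactants: 9 pent-1-en-3-one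
Product: 11 2-(2-bromoethyl)-2-ethyl-1,3-dioxolane, via 1-bromopentan-3-one 10 (not isolated)
Conditions: HBr (gas), CH2Cl2, 0 °C; then ethane-1,2-diol, p-toluenesulfonic acid (cat.), rt
Reagents that add atoms: hydrogen bromide, Br; ethane-1,2-diol, OCCO
Why: Conjugate hydrobromination of the enone followed by acid-catalysed ketalisation is the standard way to a ketone-masked beta-bromo ketone, here the C1–C4 unit with the C4 methyl.

**Step 6**
Reactants: 8 (5S,6R)-6-allyl-2-iodo-5,6-dimethylcyclohex-2-en-1-one; 11 2-(2-bromoethyl)-2-ethyl-1,3-dioxolane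
Product: 13 (5S,6R)-6-allyl-1-[2-(2-ethyl-1,3-dioxolan-2-yl)ethyl]-2-iodo-5,6-dimethylcyclohex-2-en-1-ol, via Grignard reagent 12 (not isolated)
Conditions: 11, Mg, THF, 25 °C; then 8, LaCl3·2LiCl, THF, −78 → 0 °C; aqueous work-up
Reagents that add atoms: none
Why: The Grignard reagent adds 1,2 to the non-enolisable C10 carbonyl (Grignard addition), the oxophilic lanthanum salt favouring carbonyl addition over iodine–magnesium exchange or reduction; the C10 configuration is irrelevant because C10 becomes sp2 in step 7.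

**Step 7**
Reactants: 13 (5S,6R)-6-allyl-1-[2-(2-ethyl-1,3-dioxolan-2-yl)ethyl]-2-iodo-5,6-dimethylcyclohex-2-en-1-ol
Product: 14 (4R,5S)-4-allyl-3-[2-(2-ethyl-1,3-dioxolan-2-yl)ethyl]-2-iodo-4,5-dimethylcyclohex-2-en-1-one
Conditions: pyridinium chlorochromate [C5H5NH][CrO3Cl], NaOAc, 4 Å molecular sieves, CH2Cl2, rt
Reagents that add atoms: pyridinium chlorochromate (supplies the carbonyl oxygen), [O-][Cr](=O)(=O)Cl.c1cc[nH+]cc1
Why: The chromate ester of the tertiary allylic alcohol undergoes a [3,3] shift to C6 and is then oxidised (Dauben oxidative transposition), giving the C6 ketone with the tetrasubstituted C5=C10 alkene while the acetate buffer protects the ketal.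

**Step 8**
Reactants: 14 (4R,5S)-4-allyl-3-[2-(2-ethyl-1,3-dioxolan-2-yl)ethyl]-2-iodo-4,5-dimethylcyclohex-2-en-1-one
Product: 15 (1S,4R,5S)-4-allyl-3-[2-(2-ethyl-1,3-dioxolan-2-yl)ethyl]-2-iodo-4,5-dimethylcyclohex-2-en-1-ol
Conditions: (R)-1-methyl-3,3-diphenyltetrahydro-1H,3H-pyrrolo[1,2-c][1,3,2]oxazaborole (20 mol %), catecholborane, toluene, −78 → −40 °C
Reagents that add atoms: none
Why: In the Corey–Bakshi–Shibata reduction the ketone binds the oxazaborolidine boron anti to its larger substituent, the iodoalkene side, and the (R)-catalyst delivers hydride to the Re face of C6 to give the (S)-alcohol under catalyst control, while catecholborane at low temperature does not hydroborate the allyl group.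

**Step 9**
Reactants: 15 (1S,4R,5S)-4-allyl-3-[2-(2-ethyl-1,3-dioxolan-2-yl)ethyl]-2-iodo-4,5-dimethylcyclohex-2-en-1-ol
Product: 16 tert-butyl({(1S,4R,5S)-4-allyl-3-[2-(2-ethyl-1,3-dioxolan-2-yl)ethyl]-2-iodo-4,5-dimethylcyclohex-2-en-1-yl}oxy)dimethylsilane
Conditions: TBSCl, imidazole, 4-(dimethylamino)pyridine (cat.), DMF, 40 °C
Reagents that add atoms: tert-butyldimethylsilyl chloride, CC(C)(C)[Si](C)(C)Cl
Why: Silyl ether formation protects the C6 alcohol from base and palladium and installs the bulky group that later directs the aldol at C4.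

**Step 10**
Reactants: 16 tert-butyl({(1S,4R,5S)-4-allyl-3-[2-(2-ethyl-1,3-dioxolan-2-yl)ethyl]-2-iodo-4,5-dimethylcyclohex-2-en-1-yl}oxy)dimethylsilane
Product: 17 1-[(3S,5S,6R)-6-allyl-3-(tert-butyldimethylsilyloxy)-2-iodo-5,6-dimethylcyclohex-1-en-1-yl]pentan-3-one
Conditions: pyridinium p-toluenesulfonate (20 mol %), acetone/H2O 9:1, 50 °C
Reagents that add atoms: water, O
Why: Mild acid-catalysed ketal hydrolysis frees the C3 ethyl ketone, and a secondary silyl ether and an alkenyl iodide are stable to this weak acid.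

**Step 11**
Reactants: 17 1-[(3S,5S,6R)-6-allyl-3-(tert-butyldimethylsilyloxy)-2-iodo-5,6-dimethylcyclohex-1-en-1-yl]pentan-3-one
Product: 18 (5R,6S,8S)-5-allyl-8-(tert-butyldimethylsilyloxy)-1,5,6-trimethyl-3,4,5,6,7,8-hexahydronaphthalen-2(1H)-one
Conditions: Pd2(dba)3 (5 mol %), bis[2-(diphenylphosphino)phenyl] ether (12 mol %), NaOt-Bu, THF, 65 °C; AcOH quench at 0 °C
Reagents that add atoms: none
Why: Zerovalent palladium inserts into the C5–I bond, the sodium enolate of the ethyl ketone displaces iodide and C4–C5 reductive elimination closes ring A (palladium-catalysed intramolecular alpha-alkenylation of a ketone); coupling through C2 would need a cyclobutane, so only the six-membered ring can form, and C4 arises as an inconsequential epimer mixture.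

**Step 12**
Reactants: 18 (5R,6S,8S)-5-allyl-8-(tert-butyldimethylsilyloxy)-1,5,6-trimethyl-3,4,5,6,7,8-hexahydronaphthalen-2(1H)-one; 19 formaldehyde
Product: 21 (1S,5R,6S,8S)-5-allyl-8-(tert-butyldimethylsilyloxy)-1-(hydroxymethyl)-1,5,6-trimethyl-3,4,5,6,7,8-hexahydronaphthalen-2(1H)-one, via potassium dienolate 20 (not isolated)
Conditions: KN(SiMe3)2, THF, −78 °C; CH2O (gas, from cracked paraformaldehyde), −78 °C; AcOH quench at −78 °C
Reagents that add atoms: none
Why: The amide base removes the doubly activated C4 proton to give the conjugated dienolate, which adds through its alpha-carbon C4 to formaldehyde (aldol hydroxymethylation) on the face opposite the C6 silyloxy group, held pseudoaxial by allylic strain against the C4 methyl, so C19 ends trans to the C6 oxygen and C4 is (S).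

**Step 13**
Reactants: 22 3-(4-hydroxyphenyl)propanoic acid
Product: 24 3-[4-(tert-butyldimethylsilyloxy)phenyl]propanoic acid, via silyl ester 23 (not isolated)
Conditions: TBSCl (2.2 equiv), imidazole, DMF, rt; then AcOH/THF/H2O, rt
Reagents that add atoms: tert-butyldimethylsilyl chloride, CC(C)(C)[Si](C)(C)Cl
Why: Double silylation followed by selective hydrolysis of the far more labile silyl ester leaves the phenol protected as its aryl silyl ether and the acid free.

**Step 14**
Reactants: 21 (1S,5R,6S,8S)-5-allyl-8-(tert-butyldimethylsilyloxy)-1-(hydroxymethyl)-1,5,6-trimethyl-3,4,5,6,7,8-hexahydronaphthalen-2(1H)-one; 24 3-[4-(tert-butyldimethylsilyloxy)phenyl]propanoic acid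
Product: 25 [(1S,5R,6S,8S)-5-allyl-8-(tert-butyldimethylsilyloxy)-1,5,6-trimethyl-2-oxo-1,2,3,4,5,6,7,8-octahydronaphthalen-1-yl]methyl 3-[4-(tert-butyldimethylsilyloxy)phenyl]propanoate
Conditions: dicyclohexylcarbodiimide, 4-(dimethylamino)pyridine (20 mol %), CH2Cl2, 0 °C → rt
Reagents that add atoms: none
Why: Carbodiimide activation and acyl transfer through the acylpyridinium ion (Steglich esterification) acylate the hindered primary alcohol under conditions too mild for retro-aldol loss of formaldehyde.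

**Step 15**
Reactants: 25 [(1S,5R,6S,8S)-5-allyl-8-(tert-butyldimethylsilyloxy)-1,5,6-trimethyl-2-oxo-1,2,3,4,5,6,7,8-octahydronaphthalen-1-yl]methyl 3-[4-(tert-butyldimethylsilyloxy)phenyl]propanoate
Product: 26 [(1S,5R,6S,8S)-8-(tert-butyldimethylsilyloxy)-1,5,6-trimethyl-2-oxo-5-(3-oxopropyl)-1,2,3,4,5,6,7,8-octahydronaphthalen-1-yl]methyl 3-[4-(tert-butyldimethylsilyloxy)phenyl]propanoate
Conditions: PdCl2(PhCN)2 (12 mol %), CuCl2·2H2O (12 mol %), AgNO2 (6 mol %), O2 (1 atm), t-BuOH/MeNO2 15:1, rt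
Reagents that add atoms: dioxygen (terminal oxidant and oxygen source through the nitrite co-catalyst), O=O
Why: The nitrite-modified Wacker-type oxidation delivers oxygen to the terminal carbon of an unbiased monosubstituted alkene, giving the C13 aldehyde, while the tetrasubstituted C5=C10 alkene is too hindered to bind palladium.

**Step 16**
Reactants: 26 [(1S,5R,6S,8S)-8-(tert-butyldimethylsilyloxy)-1,5,6-trimethyl-2-oxo-5-(3-oxopropyl)-1,2,3,4,5,6,7,8-octahydronaphthalen-1-yl]methyl 3-[4-(tert-butyldimethylsilyloxy)phenyl]propanoate; 19 formaldehyde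
Product: 27 [(1S,5R,6S,8S)-8-(tert-butyldimethylsilyloxy)-5-(4-hydroxy-3-oxobutyl)-1,5,6-trimethyl-2-oxo-1,2,3,4,5,6,7,8-octahydronaphthalen-1-yl]methyl 3-[4-(tert-butyldimethylsilyloxy)phenyl]propanoate
Conditions: (CH2O)n, 3-(2,6-diisopropylphenyl)-4,5-dimethylthiazolium perchlorate (10 mol %), i-Pr2NEt (10 mol %), THF, 60 °C
Reagents that add atoms: none
Why: The thiazolylidene carbene converts the aldehyde into an acyl-anion equivalent that adds to formaldehyde (crossed benzoin-type hydroxymethylation), making C13 a ketone bearing the C16 hydroxymethyl group without touching the hindered C3 ketone.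

**Step 17**
Reactants: 27 [(1S,5R,6S,8S)-8-(tert-butyldimethylsilyloxy)-5-(4-hydroxy-3-oxobutyl)-1,5,6-trimethyl-2-oxo-1,2,3,4,5,6,7,8-octahydronaphthalen-1-yl]methyl 3-[4-(tert-butyldimethylsilyloxy)phenyl]propanoate; 28 (triphenylphosphoranylidene)ketene
Product: 29 [(1S,5R,6S,8S)-8-(tert-butyldimethylsilyloxy)-1,5,6-trimethyl-2-oxo-5-[2-(5-oxo-2,5-dihydrofuran-3-yl)ethyl]-1,2,3,4,5,6,7,8-octahydronaphthalen-1-yl]methyl 3-[4-(tert-butyldimethylsilyloxy)phenyl]propanoate
Conditions: toluene, 90 °C
Reagents that add atoms: none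
Why: The primary hydroxyl adds to the ketene to give an ester-stabilised ylide that closes onto the adjacent C13 ketone by intramolecular Wittig olefination, forming the beta-substituted butenolide; the tethered ylide cannot reach the remote C3 ketone.

**Step 18**
Reactants: 29 [(1S,5R,6S,8S)-8-(tert-butyldimethylsilyloxy)-1,5,6-trimethyl-2-oxo-5-[2-(5-oxo-2,5-dihydrofuran-3-yl)ethyl]-1,2,3,4,5,6,7,8-octahydronaphthalen-1-yl]methyl 3-[4-(tert-butyldimethylsilyloxy)phenyl]propanoate
Product: 30 [(1S,5R,6S,8S)-8-hydroxy-1,5,6-trimethyl-2-oxo-5-[2-(5-oxo-2,5-dihydrofuran-3-yl)ethyl]-1,2,3,4,5,6,7,8-octahydronaphthalen-1-yl]methyl 3-(4-hydroxyphenyl)propanoate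
Conditions: HF·pyridine, pyridine/THF, 0 °C → rt
Reagents that add atoms: none
Why: Fluoride-mediated desilylation removes the aryl and the secondary alkyl silyl ethers under buffered conditions that spare the butenolide and both esters and should not ionise the allylic C6 alcohol.

**Compound list**

1 | allyl 3-oxobutanoate | CC(=O)CC(=O)OCC=C | starting material
2 | iodomethane | CI | starting material
3 | allyl 2-methyl-3-oxobutanoate (racemic) | CC(=O)C(C)C(=O)OCC=C | intermediate
4 | (E)-but-2-enal | C/C=C/C=O | starting material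
5 | allyl (3S)-2-acetyl-2,3-dimethyl-5-oxopentanoate (C2 epimers) | C[C@@H](CC=O)C(C)(C(C)=O)C(=O)OCC=C | intermediate
6 | allyl (6S)-1,6-dimethyl-2-oxocyclohex-3-ene-1-carboxylate (C1 epimers) | C[C@H]1CC=CC(=O)C1(C)C(=O)OCC=C | intermediate
7 | (5S,6R)-6-allyl-5,6-dimethylcyclohex-2-en-1-one | C[C@H]1CC=CC(=O)[C@]1(C)CC=C | intermediate
8 | (5S,6R)-6-allyl-2-iodo-5,6-dimethylcyclohex-2-en-1-one | C[C@H]1CC=C(I)C(=O)[C@]1(C)CC=C | intermediate
9 | pent-1-en-3-one | CCC(=O)C=C | starting material
10 | 1-bromopentan-3-one | CCC(=O)CCBr | intermediate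
11 | 2-(2-bromoethyl)-2-ethyl-1,3-dioxolane | CCC1(CCBr)OCCO1 | intermediate
12 | [2-(2-ethyl-1,3-dioxolan-2-yl)ethyl]magnesium bromide | CCC1(CC[Mg]Br)OCCO1 | intermediate
13 | (5S,6R)-6-allyl-1-[2-(2-ethyl-1,3-dioxolan-2-yl)ethyl]-2-iodo-5,6-dimethylcyclohex-2-en-1-ol (C1 epimers) | C[C@H]1CC=C(I)C(O)(CCC2(CC)OCCO2)[C@]1(C)CC=C | intermediate
14 | (4R,5S)-4-allyl-3-[2-(2-ethyl-1,3-dioxolan-2-yl)ethyl]-2-iodo-4,5-dimethylcyclohex-2-en-1-one | C[C@H]1CC(=O)C(I)=C(CCC2(CC)OCCO2)[C@]1(C)CC=C | intermediate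
15 | (1S,4R,5S)-4-allyl-3-[2-(2-ethyl-1,3-dioxolan-2-yl)ethyl]-2-iodo-4,5-dimethylcyclohex-2-en-1-ol | C[C@H]1C[C@H](O)C(I)=C(CCC2(CC)OCCO2)[C@]1(C)CC=C | intermediate
16 | tert-butyl({(1S,4R,5S)-4-allyl-3-[2-(2-ethyl-1,3-dioxolan-2-yl)ethyl]-2-iodo-4,5-dimethylcyclohex-2-en-1-yl}oxy)dimethylsilane | C[C@H]1C[C@H](O[Si](C)(C)C(C)(C)C)C(I)=C(CCC2(CC)OCCO2)[C@]1(C)CC=C | intermediate
17 | 1-[(3S,5S,6R)-6-allyl-3-(tert-butyldimethylsilyloxy)-2-iodo-5,6-dimethylcyclohex-1-en-1-yl]pentan-3-one | C[C@H]1C[C@H](O[Si](C)(C)C(C)(C)C)C(I)=C(CCC(=O)CC)[C@]1(C)CC=C | intermediate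
18 | (5R,6S,8S)-5-allyl-8-(tert-butyldimethylsilyloxy)-1,5,6-trimethyl-3,4,5,6,7,8-hexahydronaphthalen-2(1H)-one (C1 epimers) | C[C@H]1C[C@H](O[Si](C)(C)C(C)(C)C)C2=C(CCC(=O)C2C)[C@]1(C)CC=C | intermediate
19 | formaldehyde (supplied as paraformaldehyde) | C=O | starting material
20 | potassium (5R,6S,8S)-5-allyl-8-(tert-butyldimethylsilyloxy)-1,5,6-trimethyl-3,4,5,6,7,8-hexahydronaphthalen-2-olate | C[C@H]1C[C@H](O[Si](C)(C)C(C)(C)C)C2=C(CCC([O-])=C2C)[C@]1(C)CC=C.[K+] | intermediate
21 | (1S,5R,6S,8S)-5-allyl-8-(tert-butyldimethylsilyloxy)-1-(hydroxymethyl)-1,5,6-trimethyl-3,4,5,6,7,8-hexahydronaphthalen-2(1H)-one | C[C@H]1C[C@H](O[Si](C)(C)C(C)(C)C)C2=C(CCC(=O)[C@]2(C)CO)[C@]1(C)CC=C | intermediate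
22 | 3-(4-hydroxyphenyl)propanoic acid | OC(=O)CCc1ccc(O)cc1 | starting material
23 | tert-butyldimethylsilyl 3-[4-(tert-butyldimethylsilyloxy)phenyl]propanoate | CC(C)(C)[Si](C)(C)OC(=O)CCc1ccc(O[Si](C)(C)C(C)(C)C)cc1 | intermediate
24 | 3-[4-(tert-butyldimethylsilyloxy)phenyl]propanoic acid | OC(=O)CCc1ccc(O[Si](C)(C)C(C)(C)C)cc1 | intermediate
25 | [(1S,5R,6S,8S)-5-allyl-8-(tert-butyldimethylsilyloxy)-1,5,6-trimethyl-2-oxo-1,2,3,4,5,6,7,8-octahydronaphthalen-1-yl]methyl 3-[4-(tert-butyldimethylsilyloxy)phenyl]propanoate | C[C@H]1C[C@H](O[Si](C)(C)C(C)(C)C)C2=C(CCC(=O)[C@]2(C)COC(=O)CCc2ccc(O[Si](C)(C)C(C)(C)C)cc2)[C@]1(C)CC=C | intermediate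
26 | [(1S,5R,6S,8S)-8-(tert-butyldimethylsilyloxy)-1,5,6-trimethyl-2-oxo-5-(3-oxopropyl)-1,2,3,4,5,6,7,8-octahydronaphthalen-1-yl]methyl 3-[4-(tert-butyldimethylsilyloxy)phenyl]propanoate | C[C@H]1C[C@H](O[Si](C)(C)C(C)(C)C)C2=C(CCC(=O)[C@]2(C)COC(=O)CCc2ccc(O[Si](C)(C)C(C)(C)C)cc2)[C@]1(C)CCC=O | intermediate
27 | [(1S,5R,6S,8S)-8-(tert-butyldimethylsilyloxy)-5-(4-hydroxy-3-oxobutyl)-1,5,6-trimethyl-2-oxo-1,2,3,4,5,6,7,8-octahydronaphthalen-1-yl]methyl 3-[4-(tert-butyldimethylsilyloxy)phenyl]propanoate | C[C@H]1C[C@H](O[Si](C)(C)C(C)(C)C)C2=C(CCC(=O)[C@]2(C)COC(=O)CCc2ccc(O[Si](C)(C)C(C)(C)C)cc2)[C@]1(C)CCC(=O)CO | intermediate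
28 | (triphenylphosphoranylidene)ketene | O=C=C=P(c1ccccc1)(c1ccccc1)c1ccccc1 | starting material
29 | [(1S,5R,6S,8S)-8-(tert-butyldimethylsilyloxy)-1,5,6-trimethyl-2-oxo-5-[2-(5-oxo-2,5-dihydrofuran-3-yl)ethyl]-1,2,3,4,5,6,7,8-octahydronaphthalen-1-yl]methyl 3-[4-(tert-butyldimethylsilyloxy)phenyl]propanoate | C[C@H]1C[C@H](O[Si](C)(C)C(C)(C)C)C2=C(CCC(=O)[C@]2(C)COC(=O)CCc2ccc(O[Si](C)(C)C(C)(C)C)cc2)[C@]1(C)CCC1=CC(=O)OC1 | intermediate
30 | [(1S,5R,6S,8S)-8-hydroxy-1,5,6-trimethyl-2-oxo-5-[2-(5-oxo-2,5-dihydrofuran-3-yl)ethyl]-1,2,3,4,5,6,7,8-octahydronaphthalen-1-yl]methyl 3-(4-hydroxyphenyl)propanoate | C[C@H]1C[C@H](O)C2=C(CCC(=O)[C@]2(C)COC(=O)CCc2ccc(O)cc2)[C@]1(C)CCC1=CC(=O)OC1 | target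

**Step count**

Total: 18 steps. Longest linear sequence: 16 steps (steps 1–4, 6–12 and 14–18); steps 5 and 13 prepare the two side reagents.

**Steps most likely to fail**

Step 11 (ring A closure). The carbon–carbon reductive elimination at the crowded, tetrasubstituted alkenylpalladium centre may be slow, so that loss of iodine by protonation, or addition of the alkenylpalladium to the C3 carbonyl, takes over. The fallback is a radical closure that sets out from 17. Silylation with triethylsilyl triflate and triethylamine should give the more substituted triethylsilyl enol ether F1. Tributyltin hydride with azobisisobutyronitrile in benzene at 80 °C then generates the C5 alkenyl radical, which should attack C4 in the 6-endo mode because the fully substituted C3 blocks the 5-exo mode, giving the bicyclic C3 triethylsilyl ether F2. Selective removal of the triethylsilyl group with pyridinium p-toluenesulfonate in methanol gives the C3 alcohol F3, and Dess–Martin oxidation returns to the route at 18.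

Step 12 (C4 hydroxymethylation). Deprotonation may go toward C2 instead of C4, or the aldol may reverse at the potassium alkoxide stage before the quench. The fallback sets out from 18: trimethylsilyl triflate and triethylamine should give the conjugated trimethylsilyl dienol ether F4, which can only form by enolisation toward C4. A Mukaiyama-type hydroxymethylation with aqueous formaldehyde and Sc(OTf)3 in THF/water then attacks C4 from the same face, anti to the C6 silyloxy group, without ever forming a basic alkoxide, and comes back to the route at 21.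

Step 16 (hydroxymethylation of the aldehyde). Self-acyloin coupling of the aliphatic aldehyde, or poor capture of the carbene adduct by formaldehyde, may dominate; the same fallback also bypasses the regioselectivity demand of step 15. It sets out from 25. Linear-selective hydroformylation (Rh(acac)(CO)2, BiPhePhos, CO/H2, toluene) should give the one-carbon-longer aldehyde F5. Condensation with glyoxylic acid and morpholinium chloride in hot aqueous dioxane gives the gamma-hydroxybutenolide F6. NaBH4 reduces the masked aldehyde, and also the C3 ketone, to give the butenolide C3 alcohol F7, and Dess–Martin oxidation of the only free hydroxyl restores the C3 ketone and returns to the route at 29.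

**Further compounds**

F1 | step 11 | tert-butyl({(1S,4R,5S)-4-allyl-2-iodo-4,5-dimethyl-3-[3-(triethylsilyloxy)pent-3-en-1-yl]cyclohex-2-en-1-yl}oxy)dimethylsilane | C[C@H]1C[C@H](O[Si](C)(C)C(C)(C)C)C(I)=C(CCC(O[Si](CC)(CC)CC)=CC)[C@]1(C)CC=C
F2 | step 11 | (5R,6S,8S)-5-allyl-8-(tert-butyldimethylsilyloxy)-1,5,6-trimethyl-2-(triethylsilyloxy)-1,2,3,4,5,6,7,8-octahydronaphthalene | C[C@H]1C[C@H](O[Si](C)(C)C(C)(C)C)C2=C(CCC(O[Si](CC)(CC)CC)C2C)[C@]1(C)CC=C
F3 | step 11 | (5R,6S,8S)-5-allyl-8-(tert-butyldimethylsilyloxy)-1,5,6-trimethyl-1,2,3,4,5,6,7,8-octahydronaphthalen-2-ol | C[C@H]1C[C@H](O[Si](C)(C)C(C)(C)C)C2=C(CCC(O)C2C)[C@]1(C)CC=C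
F4 | step 12 | (5R,6S,8S)-5-allyl-8-(tert-butyldimethylsilyloxy)-1,5,6-trimethyl-2-(trimethylsilyloxy)-3,4,5,6,7,8-hexahydronaphthalene | C[C@H]1C[C@H](O[Si](C)(C)C(C)(C)C)C2=C(CCC(O[Si](C)(C)C)=C2C)[C@]1(C)CC=C
F5 | step 16 | [(1S,5R,6S,8S)-8-(tert-butyldimethylsilyloxy)-1,5,6-trimethyl-2-oxo-5-(4-oxobutyl)-1,2,3,4,5,6,7,8-octahydronaphthalen-1-yl]methyl 3-[4-(tert-butyldimethylsilyloxy)phenyl]propanoate | C[C@H]1C[C@H](O[Si](C)(C)C(C)(C)C)C2=C(CCC(=O)[C@]2(C)COC(=O)CCc2ccc(O[Si](C)(C)C(C)(C)C)cc2)[C@]1(C)CCCC=O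
F6 | step 16 | [(1S,5R,6S,8S)-8-(tert-butyldimethylsilyloxy)-5-[2-(2-hydroxy-5-oxo-2,5-dihydrofuran-3-yl)ethyl]-1,5,6-trimethyl-2-oxo-1,2,3,4,5,6,7,8-octahydronaphthalen-1-yl]methyl 3-[4-(tert-butyldimethylsilyloxy)phenyl]propanoate | C[C@H]1C[C@H](O[Si](C)(C)C(C)(C)C)C2=C(CCC(=O)[C@]2(C)COC(=O)CCc2ccc(O[Si](C)(C)C(C)(C)C)cc2)[C@]1(C)CCC1=CC(=O)OC1O
F7 | step 16 | [(1S,5R,6S,8S)-8-(tert-butyldimethylsilyloxy)-2-hydroxy-1,5,6-trimethyl-5-[2-(5-oxo-2,5-dihydrofuran-3-yl)ethyl]-1,2,3,4,5,6,7,8-octahydronaphthalen-1-yl]methyl 3-[4-(tert-butyldimethylsilyloxy)phenyl]propanoate | C[C@H]1C[C@H](O[Si](C)(C)C(C)(C)C)C2=C(CCC(O)[C@]2(C)COC(=O)CCc2ccc(O[Si](C)(C)C(C)(C)C)cc2)[C@]1(C)CCC1=CC(=O)OC1
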